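**Retrosynthetic overview** (cycloundecene locants: C1 ester carbon, C3=C4 ring alkene, C7 methylidene carbon, C8 hydroperoxide carbon, C10 CMe2)
1. Target ⇐ release of OOH and phenol ⇐ SN2 inversion of an (8R)-allylic mesylate by a peroxyketal anion ⇐ CBS reduction of the macrocyclic α-methylene ketone.
2. Eleven-membered carbocycle (the only ring of the target, formed second) ⇐ Cr/Ni vinyl bromide–aldehyde closure of the C7–C8 bond.
3. Acyclic (Z)-trienol ⇐ new Me3SiOTf-catalysed ring-opening allylation of a 3,6-dihydro-2H-pyran with 2-bromoallyltrimethylsilane (C5–C6 bond; the cis ring geometry becomes the Z alkene).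
4. Dihydropyran (temporary six-membered ring, formed first) ⇐ catalytic asymmetric oxa-[4+2] of 3,3-dimethylpent-4-enal with isoprene, which sets the ester-bearing stereocentre.
5. Inputs, all achiral: methyl 3,3-dimethylpent-4-enoate, isoprene, 2-bromoallyltrimethylsilane, p-coumaric acid, 2,3-dimethylbut-2-ene.

Assumption: the ring alkene is taken as Z exactly as the SMILES writes it (the two ring CH2 groups cis), and the catalyst antipodes in steps 2 and 9 are those predicted by the usual face-selectivity models.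

**Step 1**
Reactants: 1 methyl 3,3-dimethylpent-4-enoate
Product: 2 3,3-dimethylpent-4-enal
Conditions: iBu2AlH (1.05 equiv), CH2Cl2, −78 °C; Rochelle salt work-up; used as a solution (volatile)
Reagents that add atoms: none
Why: Partial ester reduction with iBu2AlH stops at the aluminium hemiacetal at −78 °C and gives the aldehyde on work-up; no stereocentre is involved.

**Step 2**
Reactants: 2 3,3-dimethylpent-4-enal; 3 isoprene
Product: 4 (2S)-2-(2,2-dimethylbut-3-en-1-yl)-4-methyl-3,6-dihydro-2H-pyran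
Conditions: isoprene (3 equiv), confined chiral imidodiphosphorimidate (IDPi) Brønsted acid (2 mol%), CH2Cl2, −40 °C
Reagents that add atoms: none
Why: Organocatalytic asymmetric oxa-Diels–Alder (hetero-[4+2]) reaction: the chiral IDPi anion pairs with the protonated aldehyde and isoprene adds to its Si face through the tertiary allyl cation-like terminus, giving the 4-methyl regioisomer and the (S) stereocentre (the later C1, R in the target after the CIP priority change), while the ring fixes the cis geometry of the trisubstituted alkene.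

**Step 3**
Reactants: 4 (2S)-2-(2,2-dimethylbut-3-en-1-yl)-4-methyl-3,6-dihydro-2H-pyran; 5 (2-bromoprop-2-en-1-yl)trimethylsilane
Product: 7 (5S,7Z)-11-bromo-3,3,7-trimethyldodeca-1,7,11-trien-5-ol, via trimethylsilyl ether 6 (not isolated)
Conditions: 5 (2 equiv), Me3SiOTf (15 mol%), 2,6-di-tert-butyl-4-methylpyridine (20 mol%), CH2Cl2, −78 to −30 °C; then K2CO3 (cat.), MeOH, 0 °C
Reagents that add atoms: none
Why: Proposed new method: Me3SiOTf silylates the ring oxygen of 4, and of the two C–O bonds only the primary allylic O–CH2 bond (prenyl-type, γ,γ-disubstituted) can break, so allylsilane 5 attacks that CH2 terminus (SN2 on the oxonium or capture of the tight allyl cation/silyl ether pair at low temperature, faster than rotation of the former ring alkene), which forms the C5–C6 bond of the target, transfers the cis ring geometry into the Z-trisubstituted alkene, leaves the carbinol stereocentre untouched and, by loss of Me3Si+ from the β-silyl cation, regenerates Me3SiOTf; the closest known reaction types are the Me3SiOTf-catalysed Hosomi–Sakurai allylation of acetals and the Lewis-acid SN1 allylation of prenyl-type ethers and halides by allylsilanes, neither shown for ring opening of a simple cyclic allyl ether.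

**Step 4**
Reactants: 8 p-coumaric acid
Product: 10 (2E)-3-{4-[(triisopropylsilyl)oxy]phenyl}prop-2-enoic acid, via bis-silyl derivative 9 (not isolated)
Conditions: iPr3SiCl (2.3 equiv), imidazole, DMF, rt; then AcOH/THF/H2O, rt
Reagents that add atoms: chlorotriisopropylsilane, CC(C)[Si](Cl)(C(C)C)C(C)C
Why: Standard phenol protection: both OH groups are silylated and the labile silyl ester is hydrolysed selectively, leaving the base-robust aryl triisopropylsilyl ether.

**Step 5**
Reactants: 7 (5S,7Z)-11-bromo-3,3,7-trimethyldodeca-1,7,11-trien-5-ol; 10 (2E)-3-{4-[(triisopropylsilyl)oxy]phenyl}prop-2-enoic acid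
Product: 11 (5S,7Z)-11-bromo-3,3,7-trimethyldodeca-1,7,11-trien-5-yl (2E)-3-{4-[(triisopropylsilyl)oxy]phenyl}prop-2-enoate
Conditions: DCC (1.3 equiv), DMAP (0.3 equiv), CH2Cl2, 0 °C to rt
Reagents that add atoms: none
Why: Steglich esterification acylates the alcohol oxygen without breaking the carbinol C–O bond, so the configuration is retained and the hydroxyl is masked as the final ester before the aldehyde is unveiled (this avoids lactol formation).

**Step 6**
Reactants: 11 (5S,7Z)-11-bromo-3,3,7-trimethyldodeca-1,7,11-trien-5-yl (2E)-3-{4-[(triisopropylsilyl)oxy]phenyl}prop-2-enoate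
Product: 12 (5R,7Z)-11-bromo-3,3,7-trimethyl-1-oxododeca-7,11-dien-5-yl (2E)-3-{4-[(triisopropylsilyl)oxy]phenyl}prop-2-enoate
Conditions: PdCl2(PhCN)2 (12 mol%), CuCl2·2H2O (12 mol%), AgNO2 (6 mol%), tBuOH/MeNO2 15:1, O2 (1 atm), rt
Reagents that add atoms: dioxygen, O=O
Why: Nitrite-modified aldehyde-selective Wacker oxidation: the quaternary allylic carbon blocks Markovnikov attack, so divalent palladium delivers oxygen to the terminal carbon of the vinyl group only, while the trisubstituted alkene, the bromoalkene and the cinnamate are inert (the descriptor changes from S to R only through CIP priorities).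

**Step 7**
Reactants: 12 (5R,7Z)-11-bromo-3,3,7-trimethyl-1-oxododeca-7,11-dien-5-yl (2E)-3-{4-[(triisopropylsilyl)oxy]phenyl}prop-2-enoate
Product: 13 (1R,3Z)-8-hydroxy-3,10,10-trimethyl-7-methylidenecycloundec-3-en-1-yl (2E)-3-{4-[(triisopropylsilyl)oxy]phenyl}prop-2-enoate (both C8 epimers)
Conditions: CrCl2 (8 equiv), NiCl2 (2 mol%), degassed DMSO/THF, 0.003 M, rt
Reagents that add atoms: none
Why: Nozaki–Hiyama–Kishi macrocyclisation: zerovalent nickel inserts into the C–Br bond, transmetalation gives a vinyl species of trivalent chromium that adds only to the aldehyde and closes the eleven-membered ring at C7–C8 under high dilution; the new carbinol centre is not controlled here and is reset in steps 8 and 9.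

**Step 8**
Reactants: 13 (1R,3Z)-8-hydroxy-3,10,10-trimethyl-7-methylidenecycloundec-3-en-1-yl (2E)-3-{4-[(triisopropylsilyl)oxy]phenyl}prop-2-enoate
Product: 14 (1R,3Z)-3,10,10-trimethyl-7-methylidene-8-oxocycloundec-3-en-1-yl (2E)-3-{4-[(triisopropylsilyl)oxy]phenyl}prop-2-enoate
Conditions: Dess–Martin periodinane (1.3 equiv), CH2Cl2, 0 °C; used at once
Reagents that add atoms: none
Why: Dess–Martin oxidation of the allylic alcohol converges both C8 epimers to one α-methylene ketone under neutral, mild conditions.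

**Step 9**
Reactants: 14 (1R,3Z)-3,10,10-trimethyl-7-methylidene-8-oxocycloundec-3-en-1-yl (2E)-3-{4-[(triisopropylsilyl)oxy]phenyl}prop-2-enoate
Product: 15 (1R,3Z,8R)-8-hydroxy-3,10,10-trimethyl-7-methylidenecycloundec-3-en-1-yl (2E)-3-{4-[(triisopropylsilyl)oxy]phenyl}prop-2-enoate
Conditions: (S)-2-methyl-CBS-oxazaborolidine (0.2 equiv), catecholborane (1.5 equiv), toluene, −78 °C; aqueous work-up
Reagents that add atoms: none
Why: Corey–Bakshi–Shibata reduction: the ketone binds the (S)-oxazaborolidine with the alkenyl branch as the large group and hydride is delivered to give the (8R)-allylic alcohol under catalyst control, while catecholborane at −78 °C avoids hydroboration and conjugate reduction.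

**Step 10**
Reactants: 16 2,3-dimethylbut-2-ene
Product: 17 2-methoxypropan-2-yl hydroperoxide
Conditions: O3, MeOH/CH2Cl2, −78 °C
Reagents that add atoms: ozone, [O-][O+]=O; methanol, CO
Why: Ozonolysis in methanol: the carbonyl oxide formed from the tetrasubstituted alkene is trapped by MeOH to give the α-methoxy hydroperoxide (a protected form of H2O2).

**Step 11**
Reactants: 15 (1R,3Z,8R)-8-hydroxy-3,10,10-trimethyl-7-methylidenecycloundec-3-en-1-yl (2E)-3-{4-[(triisopropylsilyl)oxy]phenyl}prop-2-enoate; 17 2-methoxypropan-2-yl hydroperoxide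
Product: 19 (1R,3Z,8S)-8-[(2-methoxypropan-2-yl)peroxy]-3,10,10-trimethyl-7-methylidenecycloundec-3-en-1-yl (2E)-3-{4-[(triisopropylsilyl)oxy]phenyl}prop-2-enoate, via allylic mesylate 18 (not isolated)
Conditions: MsCl, Et3N, CH2Cl2, −30 °C; cold solution added to 17 (3 equiv), KOtBu (2.5 equiv), DMF, −20 to 0 °C
Reagents that add atoms: methanesulfonyl chloride, CS(=O)(=O)Cl (its atoms stay only in 18)
Why: Mesylation followed by SN2 displacement with the peroxide anion (peroxyketal alkylation) inverts C8, turning the (R)-carbinol into the (S)-peroxide; the α-effect nucleophile and low temperature favour direct substitution over SN2' attack and elimination.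

**Step 12**
Reactants: 19 (1R,3Z,8S)-8-[(2-methoxypropan-2-yl)peroxy]-3,10,10-trimethyl-7-methylidenecycloundec-3-en-1-yl (2E)-3-{4-[(triisopropylsilyl)oxy]phenyl}prop-2-enoate
Product: 21 (1R,3Z,8S)-8-hydroperoxy-3,10,10-trimethyl-7-methylidenecycloundec-3-en-1-yl (2E)-3-(4-hydroxyphenyl)prop-2-enoate, via phenol peroxyketal 20 (not isolated)
Conditions: Bu4NF (1.1 equiv), AcOH (1.5 equiv), THF, 0 °C; then AcOH/H2O added, rt
Reagents that add atoms: none
Why: Buffered fluoride cleaves the aryl silyl ether and mild aqueous acid then hydrolyses the peroxyketal to the free hydroperoxide; neither stage touches the stereocentres, the ester or the alkenes.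

**Compound list**
1 | methyl 3,3-dimethylpent-4-enoate | COC(=O)CC(C)(C)C=C | starting material
2 | 3,3-dimethylpent-4-enal | O=CCC(C)(C)C=C | intermediate
3 | isoprene (2-methylbuta-1,3-diene) | C=CC(C)=C | starting material
4 | (2S)-2-(2,2-dimethylbut-3-en-1-yl)-4-methyl-3,6-dihydro-2H-pyran | CC1=CCO[C@H](CC(C)(C)C=C)C1 | intermediate
5 | (2-bromoprop-2-en-1-yl)trimethylsilane | C=C(Br)C[Si](C)(C)C | starting material
6 | {[(5S,7Z)-11-bromo-3,3,7-trimethyldodeca-1,7,11-trien-5-yl]oxy}trimethylsilane | C=C(Br)CC/C=C(/C)C[C@H](O[Si](C)(C)C)CC(C)(C)C=C | intermediate (not isolated)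
7 | (5S,7Z)-11-bromo-3,3,7-trimethyldodeca-1,7,11-trien-5-ol | C=C(Br)CC/C=C(/C)C[C@H](O)CC(C)(C)C=C | intermediate
8 | p-coumaric acid, (2E)-3-(4-hydroxyphenyl)prop-2-enoic acid | OC(=O)/C=C/c1ccc(O)cc1 | starting material
9 | triisopropylsilyl (2E)-3-{4-[(triisopropylsilyl)oxy]phenyl}prop-2-enoate | CC(C)[Si](OC(=O)/C=C/c1ccc(O[Si](C(C)C)(C(C)C)C(C)C)cc1)(C(C)C)C(C)C | intermediate (not isolated)
10 | (2E)-3-{4-[(triisopropylsilyl)oxy]phenyl}prop-2-enoic acid | OC(=O)/C=C/c1ccc(O[Si](C(C)C)(C(C)C)C(C)C)cc1 | intermediate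
11 | (5S,7Z)-11-bromo-3,3,7-trimethyldodeca-1,7,11-trien-5-yl (2E)-3-{4-[(triisopropylsilyl)oxy]phenyl}prop-2-enoate | C=C(Br)CC/C=C(/C)C[C@H](OC(=O)/C=C/c1ccc(O[Si](C(C)C)(C(C)C)C(C)C)cc1)CC(C)(C)C=C | intermediate
12 | (5R,7Z)-11-bromo-3,3,7-trimethyl-1-oxododeca-7,11-dien-5-yl (2E)-3-{4-[(triisopropylsilyl)oxy]phenyl}prop-2-enoate | C=C(Br)CC/C=C(/C)C[C@H](OC(=O)/C=C/c1ccc(O[Si](C(C)C)(C(C)C)C(C)C)cc1)CC(C)(C)CC=O | intermediate
13 | (1R,3Z)-8-hydroxy-3,10,10-trimethyl-7-methylidenecycloundec-3-en-1-yl (2E)-3-{4-[(triisopropylsilyl)oxy]phenyl}prop-2-enoate, C8 epimers | C=C1CC/C=C(/C)C[C@H](OC(=O)/C=C/c2ccc(O[Si](C(C)C)(C(C)C)C(C)C)cc2)CC(C)(C)CC1O | intermediate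
14 | (1R,3Z)-3,10,10-trimethyl-7-methylidene-8-oxocycloundec-3-en-1-yl (2E)-3-{4-[(triisopropylsilyl)oxy]phenyl}prop-2-enoate | C=C1CC/C=C(/C)C[C@H](OC(=O)/C=C/c2ccc(O[Si](C(C)C)(C(C)C)C(C)C)cc2)CC(C)(C)CC1=O | intermediate
15 | (1R,3Z,8R)-8-hydroxy-3,10,10-trimethyl-7-methylidenecycloundec-3-en-1-yl (2E)-3-{4-[(triisopropylsilyl)oxy]phenyl}prop-2-enoate | C=C1CC/C=C(/C)C[C@H](OC(=O)/C=C/c2ccc(O[Si](C(C)C)(C(C)C)C(C)C)cc2)CC(C)(C)C[C@H]1O | intermediate
16 | 2,3-dimethylbut-2-ene | CC(C)=C(C)C | starting material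
17 | 2-methoxypropan-2-yl hydroperoxide | COC(C)(C)OO | intermediate
18 | (1R,3Z,8R)-8-(methanesulfonyloxy)-3,10,10-trimethyl-7-methylidenecycloundec-3-en-1-yl (2E)-3-{4-[(triisopropylsilyl)oxy]phenyl}prop-2-enoate | C=C1CC/C=C(/C)C[C@H](OC(=O)/C=C/c2ccc(O[Si](C(C)C)(C(C)C)C(C)C)cc2)CC(C)(C)C[C@H]1OS(C)(=O)=O | intermediate (not isolated)
19 | (1R,3Z,8S)-8-[(2-methoxypropan-2-yl)peroxy]-3,10,10-trimethyl-7-methylidenecycloundec-3-en-1-yl (2E)-3-{4-[(triisopropylsilyl)oxy]phenyl}prop-2-enoate | C=C1CC/C=C(/C)C[C@H](OC(=O)/C=C/c2ccc(O[Si](C(C)C)(C(C)C)C(C)C)cc2)CC(C)(C)C[C@@H]1OOC(C)(C)OC | intermediate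
20 | (1R,3Z,8S)-8-[(2-methoxypropan-2-yl)peroxy]-3,10,10-trimethyl-7-methylidenecycloundec-3-en-1-yl (2E)-3-(4-hydroxyphenyl)prop-2-enoate | C=C1CC/C=C(/C)C[C@H](OC(=O)/C=C/c2ccc(O)cc2)CC(C)(C)C[C@@H]1OOC(C)(C)OC | intermediate (not isolated)
21 | (1R,3Z,8S)-8-hydroperoxy-3,10,10-trimethyl-7-methylidenecycloundec-3-en-1-yl (2E)-3-(4-hydroxyphenyl)prop-2-enoate (CNP0208931.1) | C=C1CC/C=C(/C)C[C@H](OC(=O)/C=C/c2ccc(O)cc2)CC(C)(C)C[C@@H]1OO | target

**Step count**
Total: 12 steps. Longest linear sequence: 10 steps (1, 2, 3, 5, 6, 7, 8, 9, 11, 12); steps 4 and 10 are side preparations of acid 10 and hydroperoxide 17.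

**Three steps most likely to fail**

Step 3 (the proposed new ring-opening allylation; risks are no ionisation, attack at the tertiary terminus, or Z/E erosion). The fallback uses known chemistry only, sets out from 4 and comes back at 11.
- Oxidise the allylic O–CH2 of 4 with pyridinium chlorochromate (C5H5NH[CrO3Cl], CH2Cl2, reflux) to the unsaturated lactone (6S)-6-(2,2-dimethylbut-3-en-1-yl)-4-methyl-5,6-dihydro-2H-pyran-2-one F1.
- Reduce with iBu2AlH (CH2Cl2, −78 to 0 °C) to (2Z,5S)-3,7,7-trimethylnona-2,8-diene-1,5-diol F2.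
- Convert the primary allylic hydroxyl selectively (MsCl, 2,4,6-collidine, LiCl, DMF, 0 °C) to (5S,7Z)-9-chloro-3,3,7-trimethylnona-1,7-dien-5-ol F3, and silylate at once (Et3SiCl, imidazole) to {[(5S,7Z)-9-chloro-3,3,7-trimethylnona-1,7-dien-5-yl]oxy}triethylsilane F4, because the free alkoxide would re-close to 4.
- Alkylate with LiCH2C≡CSiMe3 (THF, −78 °C) to triethyl{[(5S,7Z)-3,3,7-trimethyl-12-(trimethylsilyl)dodeca-1,7-dien-11-yn-5-yl]oxy}silane F5, with the alkene geometry retained.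
- Remove both silyl groups with Bu4NF to give (5S,7Z)-3,3,7-trimethyldodeca-1,7-dien-11-yn-5-ol F6.
- Esterify with 10 (DCC, DMAP) to (5S,7Z)-3,3,7-trimethyldodeca-1,7-dien-11-yn-5-yl (2E)-3-{4-[(triisopropylsilyl)oxy]phenyl}prop-2-enoate F7.
- Bromoboration of the terminal alkyne with B-bromo-9-borabicyclo[3.3.1]nonane (CH2Cl2, 0 °C), then AcOH protonolysis, gives the 2-bromo-1-alkene 11.

Step 7 (closure of a strained eleven-membered ring by the Cr/Ni coupling). The fallback changes the ring-closing bond from C7–C8 to C5–C6; it sets out from 4 and comes back at 14. It depends on the step 3 reactivity working in intramolecular form.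
- Oxidise 4 under the step 6 Wacker conditions to 3,3-dimethyl-4-[(2R)-4-methyl-3,6-dihydro-2H-pyran-2-yl]butanal F8.
- Add the Grignard reagent made from 5 and Mg (THF) and quench with Me3SiCl to give trimethyl({5,5-dimethyl-6-[(2R)-4-methyl-3,6-dihydro-2H-pyran-2-yl]-2-[(trimethylsilyl)methyl]hex-1-en-3-yl}oxy)silane F9 (both carbinol epimers).
- Catalytic Me3SiOTf at high dilution (CH2Cl2, −78 to −30 °C) lets the tethered allylsilane open the pyran, giving (5R,7Z)-3,3,7-trimethyl-11-methylidene-1,5-bis[(trimethylsilyl)oxy]cycloundec-7-ene F10.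
- Methanolysis (K2CO3, MeOH) gives (5R,7Z)-3,3,7-trimethyl-11-methylidenecycloundec-7-ene-1,5-diol F11.
- MnO2 oxidises only the allylic hydroxyl, giving (5Z,8R)-8-hydroxy-6,10,10-trimethyl-2-methylidenecycloundec-5-en-1-one F12.
- Esterification with 10 (DCC, DMAP) gives 14, after which steps 9, 11 and 12 follow unchanged.

Step 11 (SN2 at a secondary allylic carbon in a medium ring; SN2' attack at the methylidene carbon and elimination compete). The fallback gives up stereospecific substitution for ionisation and separation; it sets out from 13 (the C8 epimer mixture, so steps 8 and 9 are skipped) and comes back at 21.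
- CBr4/PPh3 (CH2Cl2, 0 °C) gives (1R,3Z)-8-bromo-3,10,10-trimethyl-7-methylidenecycloundec-3-en-1-yl (2E)-3-{4-[(triisopropylsilyl)oxy]phenyl}prop-2-enoate F13.
- AgOCOCF3 with anhydrous H2O2 in Et2O (−78 to 0 °C) ionises the bromide and H2O2 captures the allyl cation.
- Preparative HPLC separates the C8 epimers and any primary regioisomer, giving (1R,3Z,8S)-8-hydroperoxy-3,10,10-trimethyl-7-methylidenecycloundec-3-en-1-yl (2E)-3-{4-[(triisopropylsilyl)oxy]phenyl}prop-2-enoate F14.
- Bu4NF/AcOH (THF, 0 °C) removes the silyl group to give 21.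

**Further compounds**
F1 | step 3 | (6S)-6-(2,2-dimethylbut-3-en-1-yl)-4-methyl-5,6-dihydro-2H-pyran-2-one | CC1=CC(=O)O[C@H](CC(C)(C)C=C)C1
F2 | step 3 | (2Z,5S)-3,7,7-trimethylnona-2,8-diene-1,5-diol | OC/C=C(/C)C[C@H](O)CC(C)(C)C=C
F3 | step 3 | (5S,7Z)-9-chloro-3,3,7-trimethylnona-1,7-dien-5-ol | ClC/C=C(/C)C[C@H](O)CC(C)(C)C=C
F4 | step 3 | {[(5S,7Z)-9-chloro-3,3,7-trimethylnona-1,7-dien-5-yl]oxy}triethylsilane | ClC/C=C(/C)C[C@H](O[Si](CC)(CC)CC)CC(C)(C)C=C
F5 | step 3 | triethyl{[(5S,7Z)-3,3,7-trimethyl-12-(trimethylsilyl)dodeca-1,7-dien-11-yn-5-yl]oxy}silane | C[Si](C)(C)C#CCC/C=C(/C)C[C@H](O[Si](CC)(CC)CC)CC(C)(C)C=C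
F6 | step 3 | (5S,7Z)-3,3,7-trimethyldodeca-1,7-dien-11-yn-5-ol | C#CCC/C=C(/C)C[C@H](O)CC(C)(C)C=C
F7 | step 3 | (5S,7Z)-3,3,7-trimethyldodeca-1,7-dien-11-yn-5-yl (2E)-3-{4-[(triisopropylsilyl)oxy]phenyl}prop-2-enoate | C#CCC/C=C(/C)C[C@H](OC(=O)/C=C/c1ccc(O[Si](C(C)C)(C(C)C)C(C)C)cc1)CC(C)(C)C=C
F8 | step 7 | 3,3-dimethyl-4-[(2R)-4-methyl-3,6-dihydro-2H-pyran-2-yl]butanal | CC1=CCO[C@H](CC(C)(C)CC=O)C1
F9 | step 7 | trimethyl({5,5-dimethyl-6-[(2R)-4-methyl-3,6-dihydro-2H-pyran-2-yl]-2-[(trimethylsilyl)methyl]hex-1-en-3-yl}oxy)silane, C3 epimers | CC1=CCO[C@H](CC(C)(C)CC(O[Si](C)(C)C)C(=C)C[Si](C)(C)C)C1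
F10 | step 7 | (5R,7Z)-3,3,7-trimethyl-11-methylidene-1,5-bis[(trimethylsilyl)oxy]cycloundec-7-ene, C1 epimers | C=C1CC/C=C(/C)C[C@H](O[Si](C)(C)C)CC(C)(C)CC1O[Si](C)(C)C
F11 | step 7 | (5R,7Z)-3,3,7-trimethyl-11-methylidenecycloundec-7-ene-1,5-diol, C1 epimers | C=C1CC/C=C(/C)C[C@H](O)CC(C)(C)CC1O
F12 | step 7 | (5Z,8R)-8-hydroxy-6,10,10-trimethyl-2-methylidenecycloundec-5-en-1-one | C=C1CC/C=C(/C)C[C@H](O)CC(C)(C)CC1=O
F13 | step 11 | (1R,3Z)-8-bromo-3,10,10-trimethyl-7-methylidenecycloundec-3-en-1-yl (2E)-3-{4-[(triisopropylsilyl)oxy]phenyl}prop-2-enoate, C8 epimers | C=C1CC/C=C(/C)C[C@H](OC(=O)/C=C/c2ccc(O[Si](C(C)C)(C(C)C)C(C)C)cc2)CC(C)(C)CC1Br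
F14 | step 11 | (1R,3Z,8S)-8-hydroperoxy-3,10,10-trimethyl-7-methylidenecycloundec-3-en-1-yl (2E)-3-{4-[(triisopropylsilyl)oxy]phenyl}prop-2-enoate | C=C1CC/C=C(/C)C[C@H](OC(=O)/C=C/c2ccc(O[Si](C(C)C)(C(C)C)C(C)C)cc2)CC(C)(C)C[C@@H]1OO
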